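**Plan**

- Retrosynthesis: the C7 hydroperoxide is cut back to the 7(11)-en-8-one (Schenck ene) and the two esters are removed. Ring A is then cut at C10–C1 and C2–C3 at once, which takes out C1–C2 as the vinyl group of methyl vinyl ketone. Last, C5–C4 is cut to a carvone-derived enone and a lactate enolate.
- Feature that allows the ring-A event: C10 is a quaternary carbon of ring B bearing a methyl group next to the C9 methylene, i.e. the Markovnikov carbon of a C9=C10 alkene. The oxygenated C3 lies three bonds away (C10–C5–C4–C3). A C10 radical, a two-carbon acceptor and a C3 aldehyde therefore close the six-membered ring A.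
- Forward order: ring B (C5–C10 with C14 and C11–C13) is (R)-carvone; C15–C4–C3 is (R)-lactic acid, joined by conjugate addition. Ring A is closed in step 7 by iron-hydride HAT/Giese/aldol annulation. The acetyl helper on C2 leaves by oxidation/retro-Claisen; ring B is then taken to the isopropylidene ketone and oxygenated last.
- Stereochemistry: the carvone centre (C7) sets C5 by anti addition and is erased later. The lactate-derived acetal sets C4. C5 sets C10 (anti radical attack, trans-decalin). C3 comes from a bulky hydride, and C7–OOH from α-face attack of singlet oxygen.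

Key step: step 7

Remark: eudesmane numbering is used for every intermediate (ring A = C1–C5 + C10, ring B = C5–C10, C14 on C10, C15 on C4, C11–C13 on C7); β is the face of the C10 methyl group of the target. The C2/C3 epimers of 14 and the tautomers of 15 converge in step 8, so 14 is drawn as the expected major isomer.

**Route**

Step 1
Reactants: 1 (R)-lactic acid
Product: 2 (2R,5R)-2-tert-butyl-5-methyl-1,3-dioxolan-4-one
Conditions: t-BuCHO, p-toluenesulfonic acid (cat.), H2SO4 (cat.), pentane, reflux (water separator); crystallisation at −78 °C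
Reagents that add atoms: pivalaldehyde CC(C)(C)C=O
Why: acid-catalysed acetalisation should give the thermodynamically preferred cis acetal, whose new C2 centre (tert-butyl cis to methyl) stores the lactate chirality for the later enolate reaction.

Step 2
Reactants: 3 (R)-(−)-carvone
Product: 4 (5R)-5-(2-hydroxypropan-2-yl)-2-methylcyclohex-2-en-1-one
Conditions: 50% aq. H2SO4, 0 °C
Reagents that add atoms: water O
Why: Markovnikov hydration of the 1,1-disubstituted alkene (the protonated enone is inert) masks the isopropenyl group against the later HAT step and places the C11 oxygen needed for the final elimination, without touching the stereocentre.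

Step 3
Reactants: 4 (5R)-hydroxy enone
Product: 6 (5R,6S)-bis-TES α′-silyloxy enone, via bis(triethylsilyl) dienol ether 5 (not isolated)
Conditions: LiN(i-Pr)2 (2.3 equiv), THF, −78 °C; Et3SiCl, −78 °C → rt; then mCPBA, hexane/CH2Cl2, −20 °C
Reagents that add atoms: chlorotriethylsilane CC[Si](Cl)(CC)CC; 3-chloroperbenzoic acid OOC(=O)c1cccc(Cl)c1
Why: kinetic α′-deprotonation and O-silylation followed by Rubottom oxidation (epoxidation of the silyl enol ether, 1,4-silyl shift) should put the C8 oxygen trans to the neighbouring C7 substituent, because the peracid attacks the enol ether anti to it.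

Step 4
Reactants: 2 (2R,5R)-dioxolanone; 6 (5R,6S)-bis-TES α′-silyloxy enone
Product: 9 enol triflate of the Michael adduct, via lithium dioxolanone enolate 7 (not isolated), via lithium enolate of the Michael adduct 8 (not isolated)
Conditions: 2, LiN(i-Pr)2, THF, −78 °C; 6, DMPU, −78 → −40 °C; 2-[N,N-bis(trifluoromethylsulfonyl)amino]-5-chloropyridine, −78 → 0 °C
Reagents that add atoms: 2-[N,N-bis(trifluoromethylsulfonyl)amino]-5-chloropyridine Clc1ccc(nc1)N(S(=O)(=O)C(F)(F)F)S(=O)(=O)C(F)(F)F
Why: ester-enolate Michael addition with O-triflation of the regiodefined C9 enolate should set C5 by axial attack anti to the C7 substituent (as in conjugate additions to carvone) and C4 by reaction of the enolate face anti to the tert-butyl group, each centre being fixed by its own control element.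

Step 5
Reactants: 9 enol triflate
Product: 10 C9=C10 alkene with intact dioxolanone
Conditions: Pd(OAc)2 (5 mol %), PPh3, HCO2H, n-Bu3N, DMF, 60 °C
Reagents that add atoms: none
Why: palladium-catalysed formate reduction of an enol triflate (oxidative addition to zerovalent palladium, formate exchange, loss of CO2, C–H reductive elimination) deletes the carvone oxygen at C9 and leaves the trisubstituted C9=C10 alkene with no stereocentre involved.

Step 6
Reactants: 10 alkene dioxolanone
Product: 12 (2S)-α-hydroxy aldehyde, via dioxolane lactol 11 (not isolated)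
Conditions: i-Bu2AlH, CH2Cl2, −78 °C; aq. potassium sodium tartrate; SiO2
Reagents that add atoms: none
Why: half-reduction of the lactone-type carbonyl gives a lactol that should collapse with loss of pivalaldehyde to the non-enolisable tertiary α-hydroxy aldehyde, so C4 cannot epimerise.

Step 7
Reactants: 12 α-hydroxy aldehyde; 13 methyl vinyl ketone
Product: 14 ring-A annulation product (2-acetyl-3,4-diol)
Conditions: 13 (3 equiv), Fe(acac)3 (30 mol %), PhSiH3, EtOH/(CH2OH)2, 0 °C → rt
Reagents that add atoms: none
Why: An iron hydride formed from Fe(acac)3 and PhSiH3 transfers a hydrogen atom to C9 of the C9=C10 alkene, the tertiary C10 radical adds to the terminal carbon of 13 (bond C10–C1), the α-keto radical is reduced by divalent iron to a trivalent-iron enolate, and its carbon C2 adds to the C3 aldehyde (bond C2–C3). The closest known reaction type is the iron-catalysed HAT-initiated radical–polar crossover (Giese/aldol) annulation of an alkenyl aldehyde with an enone. Ring A is closed in the aldol event as a 6-(enolexo)-exo-trig cyclisation, the bond to C10 being made intermolecularly. C10 is controlled by C5: the bulky C4 side chain sits pseudo-axial next to the trigonal C10 and the acceptor enters on the opposite (α) face, which gives the 10β-methyl/5α-H trans fusion; C2 and C3 arise in a chair aldol transition state (expected 2α-acetyl, 3β-hydroxy) and are both erased in step 8. The step needs HAT at C9=C10 only, which is secured because this is the only alkene left (the isopropenyl group has been a silyl ether since steps 2 and 3), and it needs the aldol to outrun protonation of the enolate, which the aldehyde held three bonds from C10 should secure.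

Step 8
Reactants: 14 annulation product
Product: 16 4α-hydroxy-3-ketone, via enolised 2-acetyl-3-ketone 15 (not isolated)
Conditions: DMP, CH2Cl2, rt; then K2CO3, MeOH, rt
Reagents that add atoms: none
Why: Dess–Martin oxidation of the secondary C3 alcohol (the tertiary C4 alcohol is inert) followed by retro-Claisen cleavage, in which methoxide attacks the unhindered acetyl carbonyl, should remove the helper and leave C2 as a methylene next to the C3 ketone.

Step 9
Reactants: 16 4α-hydroxy-3-ketone
Product: 17 4α-acetoxy-3-ketone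
Conditions: Ac2O, Et3N, 4-(dimethylamino)pyridine (cat.), CH2Cl2, 40 °C
Reagents that add atoms: acetic anhydride CC(=O)OC(C)=O
Why: nucleophile-catalysed acylation of the equatorial tertiary α-ketol hydroxyl is done here, before any secondary hydroxyl or angelate is present.

Step 10
Reactants: 17 4α-acetoxy-3-ketone
Product: 18 3α-hydroxy-4α-acetate
Conditions: LiBH(s-Bu)3, THF, −78 °C; AcOH, −78 °C
Reagents that add atoms: none
Why: the bulky hydride should attack the C3 ketone from the equatorial (β) side, as with 4,4-disubstituted 3-keto trans-decalins, to give the axial 3α-alcohol (3R), and the cold acidic quench is meant to prevent 4→3 acetyl migration.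

Step 11
Reactants: 18 3α-hydroxy-4α-acetate; 19 angelic acid
Product: 21 3α-angelate 4α-acetate bis-TES ether, via mixed anhydride 20 (not isolated)
Conditions: 19, 2,4,6-Cl3C6H2COCl, Et3N, toluene, rt; filter; then 18, toluene, 80 °C
Reagents that add atoms: none
Why: Yamaguchi-type mixed-anhydride esterification run without a nucleophilic catalyst and without free base should acylate the hindered axial alcohol while keeping the Z geometry of the angelate and the acetate in place.

Step 12
Reactants: 21 bis-TES ether
Product: 22 8β,11-diol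
Conditions: HF·pyridine, pyridine, THF, 0 °C → rt
Reagents that add atoms: none
Why: fluoride-driven Si–O cleavage removes both triethylsilyl ethers under conditions that leave the angelate and the tertiary acetate untouched.

Step 13
Reactants: 22 8β,11-diol
Product: 23 11-hydroxy-8-ketone
Conditions: DMP, CH2Cl2, rt
Reagents that add atoms: none
Why: Dess–Martin oxidation converts the only secondary alcohol into the C8 ketone, the tertiary C11 alcohol being inert.

Step 14
Reactants: 23 11-hydroxy-8-ketone
Product: 24 7(11)-en-8-one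
Conditions: MsCl, Et3N, CH2Cl2, 0 °C → rt
Reagents that add atoms: none
Why: mesylation of the tertiary β-hydroxyl and E1cB elimination through the C7 enolate should give the conjugated isopropylidene ketone, which erases the carvone-derived C7 centre.

Step 15
Reactants: 24 7(11)-en-8-one
Product: 25 target hydroperoxide
Conditions: O2, visible light, tetraphenylporphyrin (cat.), CH2Cl2, −20 °C
Reagents that add atoms: dioxygen O=O
Why: Schenck ene reaction of singlet oxygen with the s-cis alkylidene ketone should bond oxygen to C7 from the α face with hydrogen abstraction from a C11 methyl group (new isopropenyl group, 7S), because the β face and the only axial ring hydrogen (H-6β) are shielded by the syn-axial methyl groups on C10 and C4.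

**Compound list**

1 | (R)-lactic acid | C[C@@H](O)C(=O)O | starting material
2 | (2R,5R)-2-tert-butyl-5-methyl-1,3-dioxolan-4-one (cis acetal) | C[C@H]1O[C@@H](C(C)(C)C)OC1=O | intermediate
3 | (R)-(−)-carvone, (5R)-2-methyl-5-(prop-1-en-2-yl)cyclohex-2-en-1-one | CC1=CC[C@H](CC1=O)C(C)=C | starting material
4 | (5R)-5-(2-hydroxypropan-2-yl)-2-methylcyclohex-2-en-1-one | CC1=CC[C@H](CC1=O)C(C)(C)O | intermediate
5 | triethyl{[(6R)-3-methyl-6-[2-(triethylsilyloxy)propan-2-yl]cyclohexa-1,3-dien-2-yl]oxy}silane | CC1=CC[C@H](C=C1O[Si](CC)(CC)CC)C(C)(C)O[Si](CC)(CC)CC | intermediate (not isolated)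
6 | (5R,6S)-2-methyl-6-(triethylsilyloxy)-5-[2-(triethylsilyloxy)propan-2-yl]cyclohex-2-en-1-one (5,6-trans) | CC1=CC[C@H]([C@H](O[Si](CC)(CC)CC)C1=O)C(C)(C)O[Si](CC)(CC)CC | intermediate
7 | lithium (2R)-2-tert-butyl-5-methyl-1,3-dioxol-4-olate | [Li+].CC1=C([O-])O[C@@H](O1)C(C)(C)C | intermediate (not isolated)
8 | lithium (3R,5R,6S)-3-[(2R,4S)-2-tert-butyl-4-methyl-5-oxo-1,3-dioxolan-4-yl]-2-methyl-6-(triethylsilyloxy)-5-[2-(triethylsilyloxy)propan-2-yl]cyclohex-1-en-1-olate | [Li+].CC1=C([O-])[C@@H](O[Si](CC)(CC)CC)[C@@H](C[C@H]1[C@]2(C)O[C@@H](C(C)(C)C)OC2=O)C(C)(C)O[Si](CC)(CC)CC | intermediate (not isolated)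
9 | (3R,5R,6S)-3-[(2R,4S)-2-tert-butyl-4-methyl-5-oxo-1,3-dioxolan-4-yl]-2-methyl-6-(triethylsilyloxy)-5-[2-(triethylsilyloxy)propan-2-yl]cyclohex-1-en-1-yl trifluoromethanesulfonate | CC1=C(OS(=O)(=O)C(F)(F)F)[C@@H](O[Si](CC)(CC)CC)[C@@H](C[C@H]1[C@]2(C)O[C@@H](C(C)(C)C)OC2=O)C(C)(C)O[Si](CC)(CC)CC | intermediate
10 | (2R,5S)-2-tert-butyl-5-methyl-5-{(1R,4R,5R)-2-methyl-4-(triethylsilyloxy)-5-[2-(triethylsilyloxy)propan-2-yl]cyclohex-2-en-1-yl}-1,3-dioxolan-4-one | CC1=C[C@@H](O[Si](CC)(CC)CC)[C@@H](C[C@H]1[C@]2(C)O[C@@H](C(C)(C)C)OC2=O)C(C)(C)O[Si](CC)(CC)CC | intermediate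
11 | corresponding 1,3-dioxolan-4-ol (lactol of 10, mixture at the hemiacetal carbon) | CC1=C[C@@H](O[Si](CC)(CC)CC)[C@@H](C[C@H]1[C@]2(C)O[C@@H](C(C)(C)C)OC2O)C(C)(C)O[Si](CC)(CC)CC | intermediate (not isolated)
12 | (2S)-2-hydroxy-2-{(1R,4R,5R)-2-methyl-4-(triethylsilyloxy)-5-[2-(triethylsilyloxy)propan-2-yl]cyclohex-2-en-1-yl}propanal | CC1=C[C@@H](O[Si](CC)(CC)CC)[C@@H](C[C@H]1[C@](C)(O)C=O)C(C)(C)O[Si](CC)(CC)CC | intermediate
13 | methyl vinyl ketone (but-3-en-2-one) | C=CC(C)=O | starting material
14 | 2α-acetyl-8β,11-bis(triethylsilyloxy)eudesmane-3β,4α-diol with 5α-H, 10β-CH3 and the C7 side chain α (expected major C2/C3 isomer) | C[C@]12C[C@@H](C(C)=O)[C@H](O)[C@@](C)(O)[C@@H]1C[C@@H](C(C)(C)O[Si](CC)(CC)CC)[C@H](O[Si](CC)(CC)CC)C2 | intermediate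
15 | 2-acetyl-4α-hydroxy-8β,11-bis(triethylsilyloxy)eudesman-3-one, C7 side chain α (enolised β-diketone, C2 not defined) | C[C@]12CC(C(C)=O)C(=O)[C@@](C)(O)[C@@H]1C[C@@H](C(C)(C)O[Si](CC)(CC)CC)[C@H](O[Si](CC)(CC)CC)C2 | intermediate (not isolated)
16 | 4α-hydroxy-8β,11-bis(triethylsilyloxy)eudesman-3-one, C7 side chain α | C[C@]12CCC(=O)[C@@](C)(O)[C@@H]1C[C@@H](C(C)(C)O[Si](CC)(CC)CC)[C@H](O[Si](CC)(CC)CC)C2 | intermediate
17 | 4α-acetoxy-8β,11-bis(triethylsilyloxy)eudesman-3-one, C7 side chain α | C[C@]12CCC(=O)[C@@](C)(OC(C)=O)[C@@H]1C[C@@H](C(C)(C)O[Si](CC)(CC)CC)[C@H](O[Si](CC)(CC)CC)C2 | intermediate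
18 | 4α-acetoxy-8β,11-bis(triethylsilyloxy)eudesman-3α-ol, C7 side chain α | C[C@]12CC[C@@H](O)[C@@](C)(OC(C)=O)[C@@H]1C[C@@H](C(C)(C)O[Si](CC)(CC)CC)[C@H](O[Si](CC)(CC)CC)C2 | intermediate
19 | angelic acid, (Z)-2-methylbut-2-enoic acid | C/C=C(/C)C(=O)O | starting material
20 | (Z)-2-methylbut-2-enoic 2,4,6-trichlorobenzoic anhydride | C/C=C(/C)C(=O)OC(=O)c1c(Cl)cc(Cl)cc1Cl | intermediate (not isolated)
21 | 4α-acetoxy-3α-angeloyloxy-8β,11-bis(triethylsilyloxy)eudesmane, C7 side chain α | C[C@]12CC[C@@H](OC(=O)/C(C)=C\C)[C@@](C)(OC(C)=O)[C@@H]1C[C@@H](C(C)(C)O[Si](CC)(CC)CC)[C@H](O[Si](CC)(CC)CC)C2 | intermediate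
22 | 4α-acetoxy-3α-angeloyloxyeudesmane-8β,11-diol, C7 side chain α | C[C@]12CC[C@@H](OC(=O)/C(C)=C\C)[C@@](C)(OC(C)=O)[C@@H]1C[C@@H](C(C)(C)O)[C@H](O)C2 | intermediate
23 | 4α-acetoxy-3α-angeloyloxy-11-hydroxyeudesman-8-one, C7 side chain α | C[C@]12CC[C@@H](OC(=O)/C(C)=C\C)[C@@](C)(OC(C)=O)[C@@H]1C[C@@H](C(C)(C)O)C(=O)C2 | intermediate
24 | 4α-acetoxy-3α-angeloyloxyeudesm-7(11)-en-8-one | C[C@]12CC[C@@H](OC(=O)/C(C)=C\C)[C@@](C)(OC(C)=O)[C@@H]1CC(=C(C)C)C(=O)C2 | intermediate
25 | (3R,4S,5R,7S,10R)-4α-acetoxy-3α-angeloyloxy-7α-hydroperoxyeudesm-11-en-8-one (CNP0360871.1) | C=C(C)[C@@]1(OO)C[C@@H]2[C@](C)(CC[C@@H](OC(=O)/C(C)=C\C)[C@@]2(C)OC(C)=O)CC1=O | target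

**Step count and risks**

Total step count: 15. Longest linear sequence: 14 steps (steps 2–15, from (R)-carvone).

Steps most likely to fail:

1. Step 7. The iron enolate may be protonated, or the C10 radical reduced, before the aldol closes ring A, since ring B must turn its C7 and C8 substituents axial to bring C1 and C4 gauche; attack of the acceptor on the β face of C10 would give the cis-fused epimer. Fallback, setting out from 12 and 13 and returning at 14: the radical and ionic events are separated. Giese addition alone under proton-quench conditions (Fe(acac)3, PhSiH3, EtOH, rt) should give the open-chain keto aldehyde (2S)-2-hydroxy-2-[2-methyl-2-(3-oxobutyl)cyclohexyl]propanal derivative F3. Ring A is then closed by a reversible ionic aldol (pyrrolidine, AcOH, CH2Cl2, rt), which collects the thermodynamic chair product 14.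

2. Step 15. Oxygen may be transferred to C11 with abstraction of H-6 (the geminal regiochemistry usual for enones), or attack may occur from the β face. Fallback, setting out from 24 and returning at 25: ionic instead of pericyclic oxygenation. γ-Deprotonation with KN(SiMe3)2 (THF, −78 °C; the competing C9 methylene is neopentylic) should give the extended potassium dienolate F4, which is oxygenated by O2 at its α-carbon C7 from the α face and quenched cold with AcOH (enolate autoxidation to an α-hydroperoxy ketone).

3. Step 4. 1,2-Addition to the C9 carbonyl, proton transfer from C8–H to the ester enolate, or fragmentation of the acetal enolate above −40 °C may replace the conjugate addition. Fallback, setting out from 2 and 6 and returning at 9: a Mukaiyama–Michael route. Compound 2 is converted into the silyl ketene acetal (2R)-2-tert-butyl-5-methyl-4-(trimethylsilyloxy)-1,3-dioxole F1 (LiN(i-Pr)2, Me3SiCl, THF, −78 °C). F1 is added to 6 under Lewis-acid catalysis (Me3SiNTf2, CH2Cl2, −78 °C) with the same two facial preferences, to give the trimethylsilyl enol ether of the Michael adduct F2. F2 is converted into 9 with CsF and N-phenylbis(trifluoromethanesulfonimide) in DME.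

**Further compounds**

F1 | step 4 | (2R)-2-tert-butyl-5-methyl-4-(trimethylsilyloxy)-1,3-dioxole | CC1=C(O[Si](C)(C)C)O[C@@H](O1)C(C)(C)C
F2 | step 4 | trimethylsilyl enol ether of the Michael adduct (C9–OSiMe3 analogue of 9) | CC1=C(O[Si](C)(C)C)[C@@H](O[Si](CC)(CC)CC)[C@@H](C[C@H]1[C@]2(C)O[C@@H](C(C)(C)C)OC2=O)C(C)(C)O[Si](CC)(CC)CC
F3 | step 7 | (2S)-2-hydroxy-2-{(1R,2R,4R,5R)-2-methyl-2-(3-oxobutyl)-4-(triethylsilyloxy)-5-[2-(triethylsilyloxy)propan-2-yl]cyclohexyl}propanal (open-chain Giese adduct, C10 methyl β) | CC(=O)CC[C@]1(C)C[C@@H](O[Si](CC)(CC)CC)[C@@H](C[C@H]1[C@](C)(O)C=O)C(C)(C)O[Si](CC)(CC)CC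
F4 | step 15 | potassium 7,11(12)-dien-8-olate of 24 (extended dienolate) | [K+].C[C@]12CC[C@@H](OC(=O)/C(C)=C\C)[C@@](C)(OC(C)=O)[C@@H]1CC(C(C)=C)=C([O-])C2
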